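## Retrosynthetic overview

1. The (3S) target comes from desilylation and C4 oxidation of a cis-(3S,4S)-isoflavan-4-ol. That alcohol comes from asymmetric transfer hydrogenation with dynamic kinetic resolution of a bis-TIPS isoflavone; this sets C3, and the C4 carbinol is a temporary stereocentre and oxidation level.
2. The isoflavone comes from a Suzuki coupling that forms the C3–C1' bond between a 3-iodochromone (rings A and C) and a chromene-6-boronate (rings B and D). The boron is placed by sterically controlled C–H borylation.
3. Ring D comes from the furan ring of benzofuran-7-ol. Nickel-catalysed opening of the furan O–C2 bond with isopropenylmagnesium bromide is followed by a hydrogen shift to a vinyl ortho-quinone methide and oxa-6π closure, so five ring atoms become six by insertion of one carbon between O and the vinylic CH.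
4. Enabling feature: ring D is O(on C4')–C(CH3)2–CH=CH–C5', a benzofuran ring plus one quaternary carbon. It has a cis alkene conjugated with ring B and held ortho to a phenolic oxygen, and a tertiary allylic C–O bond that an ortho-quinone methide closes by itself. The adjacent C3'–OH completes a catechol whose magnesium salt activates the furan oxygen and cannot compete in the closure.
5. Order of ring formation: B (bought, carrying the furan ring), then D (step 1); A (bought), then C (step 6); the halves are joined in step 7.

Key step: step 1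

Assumption: the sense of induction in step 8 is assigned by analogy with aryl alkyl ketones, for which the (S,S)-catalyst gives the S alcohol; if the isoflavanone behaved otherwise, the (R,R)-catalyst would be used.

## Route

Step 1
Reactants: 1 benzofuran-7-ol
Product: 4 2,2-dimethyl-2H-chromen-8-ol, via (Z)-dienylcatechol 2 (not isolated), via vinyl ortho-quinone methide 3 (not isolated)
Conditions: isopropenylMgBr (3 equiv), NiCl2(PCy3)2 (5 mol %), toluene/THF, 0 to 50 °C, argon; then AcOH, 70 °C, one pot
Reagents that add atoms: isopropenylmagnesium bromide, CC(=C)[Mg]Br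
Why: One equivalent of the Grignard reagent converts the C7 hydroxyl into a magnesium phenoxide whose metal also binds the furan oxygen and polarises the O1–C2 bond, zerovalent nickel (formed from NiCl2(PCy3)2 and the Grignard reagent) inserts into this vinylic C–O bond with retention of geometry, and transmetalation plus reductive elimination give the magnesium salt of (Z)-dienylcatechol 2; the closest known reaction type is the nickel-catalysed Kumada-type C–O cross-coupling that opens benzofurans and other cyclic enol ethers with Grignard reagents. After acidification the phenol ortho to the side chain hands its hydrogen to the diene terminus, by a thermal [1,7]-hydrogen shift or by protonation to the tertiary allylic and benzylic cation followed by loss of the phenolic proton, which gives vinyl ortho-quinone methide 3 as in the known conversion of ortho-dienylphenols into 2H-chromenes. Ring D then closes by oxa-6π electrocyclisation of 3, oxygen bonding to the dimethyl-substituted terminus, so the five-membered ring O1–C2–C3–C3a–C7a of 1 returns as a six-membered ring with the former isopropenyl carbon inserted between O1 and C2. No stereocentre is created, the cis ring alkene is inherited from the benzofuran, and any E-diene that arises by isomerisation is drawn through the same cation under the acidic finish. The step needs chemoselectivity for the vinylic C2–O bond over the aryl C–O bonds, which is secured by the far easier nickel insertion into enol ether C–O bonds at these temperatures and by the inertness of magnesium phenoxides. It also needs a choice between the two catechol oxygens, and this is structural, since only the oxygen ortho to the side chain can reach the terminus and the other one is left as the free C8 hydroxyl.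

Step 2
Reactants: 4 2,2-dimethyl-2H-chromen-8-ol
Product: 5 2,2-dimethyl-8-(triisopropylsilyloxy)-2H-chromene
Conditions: TIPSCl, imidazole, DMF, rt
Reagents that add atoms: triisopropylsilyl chloride, CC(C)[Si](Cl)(C(C)C)C(C)C
Why: Imidazole-promoted silyl ether formation on the only hydroxyl group present; the bulky TIPS group withstands the basic, reducing and oxidising steps that follow and shields C7 in step 3.

Step 3
Reactants: 5 2,2-dimethyl-8-(triisopropylsilyloxy)-2H-chromene
Product: 6 2-[2,2-dimethyl-8-(triisopropylsilyloxy)-2H-chromen-6-yl]-4,4,5,5-tetramethyl-1,3,2-dioxaborolane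
Conditions: B2pin2, [Ir(OMe)(cod)]2 (1.5 mol %), 4,4'-di-tert-butyl-2,2'-bipyridine (3 mol %), MTBE, 60 °C
Reagents that add atoms: bis(pinacolato)diboron, CC1(C)OB(OC1(C)C)B2OC(C)(C)C(C)(C)O2
Why: Iridium-catalysed aromatic C–H borylation is governed by sterics, and in the 1,2,3-trisubstituted ring B only C6–H has hydrogen on both sides, whereas C5–H lies next to the ring-D vinyl carbon, C7–H next to OTIPS, and the two vinylic C–H bonds are crowded by the quaternary carbon and the peri hydrogen.

Step 4
Reactants: 7 1-(2,4-dihydroxy-6-methoxyphenyl)ethan-1-one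
Product: 8 1-[2-hydroxy-6-methoxy-4-(triisopropylsilyloxy)phenyl]ethan-1-one
Conditions: TIPSCl (1.05 equiv), imidazole, CH2Cl2, 0 °C
Reagents that add atoms: triisopropylsilyl chloride, CC(C)[Si](Cl)(C(C)C)C(C)C
Why: Chemoselective silylation, because the C2 hydroxyl is tied up in a hydrogen bond to the acetyl carbonyl and flanked by it, so the free and more acidic C4 hydroxyl reacts first with one equivalent of TIPSCl.

Step 5
Reactants: 8 1-[2-hydroxy-6-methoxy-4-(triisopropylsilyloxy)phenyl]ethan-1-one
Product: 9 (E)-3-(dimethylamino)-1-[2-hydroxy-6-methoxy-4-(triisopropylsilyloxy)phenyl]prop-2-en-1-one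
Conditions: DMF-DMA, toluene, 90 °C
Reagents that add atoms: N,N-dimethylformamide dimethyl acetal, COC(OC)N(C)C
Why: Enaminone formation, the condensation of a methyl ketone with an amide acetal, adds the one carbon that becomes C2 of ring C and is routine for 2-hydroxyacetophenones.

Step 6
Reactants: 9 (E)-3-(dimethylamino)-1-[2-hydroxy-6-methoxy-4-(triisopropylsilyloxy)phenyl]prop-2-en-1-one
Product: 10 3-iodo-5-methoxy-7-(triisopropylsilyloxy)-4H-chromen-4-one
Conditions: I2, CHCl3, rt
Reagents that add atoms: iodine, II
Why: Iodine-induced enaminone cyclisation, in which iodination at the enaminone α-carbon gives an iminium ion, the ortho phenol adds to it in a 6-endo-trig closure of ring C, and loss of dimethylamine gives the 3-iodochromone.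

Step 7
Reactants: 6 2-[2,2-dimethyl-8-(triisopropylsilyloxy)-2H-chromen-6-yl]-4,4,5,5-tetramethyl-1,3,2-dioxaborolane; 10 3-iodo-5-methoxy-7-(triisopropylsilyloxy)-4H-chromen-4-one
Product: 11 3-[2,2-dimethyl-8-(triisopropylsilyloxy)-2H-chromen-6-yl]-5-methoxy-7-(triisopropylsilyloxy)-4H-chromen-4-one
Conditions: Pd(dppf)Cl2 (3 mol %), K3PO4, 1,4-dioxane/H2O, 60 °C
Reagents that add atoms: none
Why: Suzuki–Miyaura coupling of a 3-iodochromone with an unhindered arylboronate is the standard entry to isoflavones, and the mild phosphate base at moderate temperature spares the aryl silyl ethers and the base-sensitive pyranone ring.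

Step 8
Reactants: 11 3-[2,2-dimethyl-8-(triisopropylsilyloxy)-2H-chromen-6-yl]-5-methoxy-7-(triisopropylsilyloxy)-4H-chromen-4-one
Product: 13 (3S,4S)-3-[2,2-dimethyl-8-(triisopropylsilyloxy)-2H-chromen-6-yl]-5-methoxy-7-(triisopropylsilyloxy)-3,4-dihydro-2H-chromen-4-ol (3,4-cis), via racemic isoflavanone 12 (not isolated)
Conditions: RuCl[(S,S)-TsDPEN](p-cymene) (2 mol %), HCO2H/Et3N, EtOAc, 40 °C
Reagents that add atoms: none
Why: Noyori-type asymmetric transfer hydrogenation first reduces the chromone C2=C3 bond to racemic isoflavanone 12, whose C3–H is acidic enough to racemise under Et3N, and the (S,S)-catalyst then reduces only the 3S ketone fast, delivering hydride to the carbonyl face opposite the C3 aryl group (the CH/π contact of the catalyst arene with ring A fixes 4S as for simple aryl ketones), so that dynamic kinetic resolution sets C3 and C4 together as the cis-(3S,4S) alcohol.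

Step 9
Reactants: 13 (3S,4S)-3-[2,2-dimethyl-8-(triisopropylsilyloxy)-2H-chromen-6-yl]-5-methoxy-7-(triisopropylsilyloxy)-3,4-dihydro-2H-chromen-4-ol
Product: 14 (3S)-3-[2,2-dimethyl-8-(triisopropylsilyloxy)-2H-chromen-6-yl]-5-methoxy-7-(triisopropylsilyloxy)-2,3-dihydro-4H-chromen-4-one
Conditions: Dess–Martin periodinane, CH2Cl2, 0 °C to rt
Reagents that add atoms: none
Why: Dess–Martin oxidation works under nearly neutral, non-enolising conditions, so the temporary C4 stereocentre is erased while C3 keeps its S configuration, and the chromene alkene and silyl ethers are inert to the reagent.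

Step 10
Reactants: 14 (3S)-3-[2,2-dimethyl-8-(triisopropylsilyloxy)-2H-chromen-6-yl]-5-methoxy-7-(triisopropylsilyloxy)-2,3-dihydro-4H-chromen-4-one
Product: 15 (3S)-7-hydroxy-3-(8-hydroxy-2,2-dimethyl-2H-chromen-6-yl)-5-methoxy-2,3-dihydro-4H-chromen-4-one (target)
Conditions: HF·pyridine, pyridine, THF, 0 °C to rt
Reagents that add atoms: none
Why: Fluoride-induced desilylation in a pyridine-buffered, weakly acidic medium frees both phenols without generating phenoxide or enolate, so that C3 is not epimerised and the acid-sensitive ring D and the C5 methyl ether stay intact.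

## Compound list

1 | benzofuran-7-ol | Oc1cccc2ccoc12 | starting material
2 | 3-[(1Z)-3-methylbuta-1,3-dien-1-yl]benzene-1,2-diol (formed first as its magnesium salt) | CC(=C)/C=C\c1cccc(O)c1O | intermediate
3 | (6Z)-2-hydroxy-6-(3-methylbut-2-en-1-ylidene)cyclohexa-2,4-dien-1-one | CC(C)=C/C=C1/C=CC=C(O)C1=O | intermediate
4 | 2,2-dimethyl-2H-chromen-8-ol | CC1(C)C=Cc2cccc(O)c2O1 | intermediate
5 | 2,2-dimethyl-8-(triisopropylsilyloxy)-2H-chromene | CC1(C)C=Cc2cccc(O[Si](C(C)C)(C(C)C)C(C)C)c2O1 | intermediate
6 | 2-[2,2-dimethyl-8-(triisopropylsilyloxy)-2H-chromen-6-yl]-4,4,5,5-tetramethyl-1,3,2-dioxaborolane | CC1(C)C=Cc2cc(B3OC(C)(C)C(C)(C)O3)cc(O[Si](C(C)C)(C(C)C)C(C)C)c2O1 | intermediate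
7 | 1-(2,4-dihydroxy-6-methoxyphenyl)ethan-1-one | CC(=O)c1c(O)cc(O)cc1OC | starting material
8 | 1-[2-hydroxy-6-methoxy-4-(triisopropylsilyloxy)phenyl]ethan-1-one | CC(=O)c1c(O)cc(O[Si](C(C)C)(C(C)C)C(C)C)cc1OC | intermediate
9 | (E)-3-(dimethylamino)-1-[2-hydroxy-6-methoxy-4-(triisopropylsilyloxy)phenyl]prop-2-en-1-one | CN(C)/C=C/C(=O)c1c(O)cc(O[Si](C(C)C)(C(C)C)C(C)C)cc1OC | intermediate
10 | 3-iodo-5-methoxy-7-(triisopropylsilyloxy)-4H-chromen-4-one | COc1cc(O[Si](C(C)C)(C(C)C)C(C)C)cc2occ(I)c(=O)c12 | intermediate
11 | 3-[2,2-dimethyl-8-(triisopropylsilyloxy)-2H-chromen-6-yl]-5-methoxy-7-(triisopropylsilyloxy)-4H-chromen-4-one | COc1cc(O[Si](C(C)C)(C(C)C)C(C)C)cc2occ(-c3cc(O[Si](C(C)C)(C(C)C)C(C)C)c4c(c3)C=CC(C)(C)O4)c(=O)c12 | intermediate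
12 | racemic 3-[2,2-dimethyl-8-(triisopropylsilyloxy)-2H-chromen-6-yl]-5-methoxy-7-(triisopropylsilyloxy)-2,3-dihydro-4H-chromen-4-one | COc1cc(O[Si](C(C)C)(C(C)C)C(C)C)cc2OCC(c3cc(O[Si](C(C)C)(C(C)C)C(C)C)c4c(c3)C=CC(C)(C)O4)C(=O)c12 | intermediate
13 | (3S,4S)-3-[2,2-dimethyl-8-(triisopropylsilyloxy)-2H-chromen-6-yl]-5-methoxy-7-(triisopropylsilyloxy)-3,4-dihydro-2H-chromen-4-ol (3,4-cis) | COc1cc(O[Si](C(C)C)(C(C)C)C(C)C)cc2c1[C@@H](O)[C@@H](c1cc(O[Si](C(C)C)(C(C)C)C(C)C)c3c(c1)C=CC(C)(C)O3)CO2 | intermediate
14 | (3S)-3-[2,2-dimethyl-8-(triisopropylsilyloxy)-2H-chromen-6-yl]-5-methoxy-7-(triisopropylsilyloxy)-2,3-dihydro-4H-chromen-4-one | COc1cc(O[Si](C(C)C)(C(C)C)C(C)C)cc2c1C(=O)[C@@H](c1cc(O[Si](C(C)C)(C(C)C)C(C)C)c3c(c1)C=CC(C)(C)O3)CO2 | intermediate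
15 | (3S)-7-hydroxy-3-(8-hydroxy-2,2-dimethyl-2H-chromen-6-yl)-5-methoxy-2,3-dihydro-4H-chromen-4-one | COc1cc(O)cc2c1C(=O)[C@@H](c1cc(O)c3c(c1)C=CC(C)(C)O3)CO2 | target

## Step count and risks

Total step count: 10.
Longest linear sequence: 7 steps (1, 2, 3, 7, 8, 9, 10). The branch 4, 5, 6 followed by 7 to 10 is equally long.

**Step 1.**
- What may go wrong: slow insertion of nickel into the electron-rich magnesium phenoxide, binding of the catalyst by the diene or catecholate that forms, and loss of material by diene oligomerisation.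
- Fallback: stoichiometric reductive ring opening instead of catalysis, setting out from 1 and returning at 5.
- Compound 1 is silylated (TIPSCl, imidazole, DMF) to 7-(triisopropylsilyloxy)benzofuran F1.
- Lithium powder with catalytic 4,4'-di-tert-butylbiphenyl in THF at 0 °C cleaves the O1–C2 bond to the (Z)-2-lithiovinyl phenoxide.
- Acetone at −78 °C traps this as 2-[(1Z)-3-hydroxy-3-methylbut-1-en-1-yl]-6-(triisopropylsilyloxy)phenol F2.
- H3PO4 in warm toluene closes ring D by cyclodehydration through the same allyl cation and quinone methide to give 5, so step 2 is no longer needed.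
- The furan ring still grows by one carbon, here the carbonyl carbon of acetone.

**Step 8.**
- What may go wrong: sluggish hydride transfer to the carbonyl group next to the C5 methoxy group, so that the resolution is incomplete. The very electron-rich benzylic alcohol may also ionise in the formic acid medium.
- Fallback: enantioselective protonation instead of reduction, setting out from 11 and returning at 14, which bypasses steps 8 and 9.
- 1,4-Reduction of 11 with LiBH(s-Bu)3 in THF at −78 °C and trapping of the enolate with Me3SiCl gives 3-[2,2-dimethyl-8-(triisopropylsilyloxy)-2H-chromen-6-yl]-5-methoxy-7-(triisopropylsilyloxy)-4-(trimethylsilyloxy)-2H-chromene F3.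
- A BINOL-derived N-triflyl thiophosphoramide catalyses its protonation with phenol as the stoichiometric proton source in toluene. This is the known catalytic enantioselective protonation of silyl enol ethers of 2-aryl cyclic ketones.
- With the catalyst antipode chosen for 3S, this gives 14 directly.

**Step 3.**
- What may go wrong: hydroboration or vinylic borylation of the ring-D alkene in competition with the aromatic C–H borylation.
- Fallback: the alkene is masked as the chromane and regenerated later, setting out from 5 and returning at 11.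
- Hydrogenation of 5 (H2, Pd/C, EtOAc) gives 2,2-dimethyl-8-(triisopropylsilyloxy)chromane F4.
- The same iridium-catalysed borylation gives 2-[2,2-dimethyl-8-(triisopropylsilyloxy)chroman-6-yl]-4,4,5,5-tetramethyl-1,3,2-dioxaborolane F5.
- Suzuki coupling of F5 with 10 under the conditions of step 7 gives 3-[2,2-dimethyl-8-(triisopropylsilyloxy)chroman-6-yl]-5-methoxy-7-(triisopropylsilyloxy)-4H-chromen-4-one F6.
- DDQ in refluxing 1,4-dioxane dehydrogenates the chromane ring. This is the known hydride abstraction from the benzylic CH2 activated by the ring oxygen, followed by proton loss, and it gives 11.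

Further compounds
F1 | step 1 | 7-(triisopropylsilyloxy)benzofuran | CC(C)[Si](Oc1cccc2ccoc12)(C(C)C)C(C)C
F2 | step 1 | 2-[(1Z)-3-hydroxy-3-methylbut-1-en-1-yl]-6-(triisopropylsilyloxy)phenol | CC(C)(O)/C=C\c1cccc(O[Si](C(C)C)(C(C)C)C(C)C)c1O
F3 | step 8 | 3-[2,2-dimethyl-8-(triisopropylsilyloxy)-2H-chromen-6-yl]-5-methoxy-7-(triisopropylsilyloxy)-4-(trimethylsilyloxy)-2H-chromene | COc1cc(O[Si](C(C)C)(C(C)C)C(C)C)cc2OCC(c3cc(O[Si](C(C)C)(C(C)C)C(C)C)c4c(c3)C=CC(C)(C)O4)=C(O[Si](C)(C)C)c12
F4 | step 3 | 2,2-dimethyl-8-(triisopropylsilyloxy)chromane | CC1(C)CCc2cccc(O[Si](C(C)C)(C(C)C)C(C)C)c2O1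
F5 | step 3 | 2-[2,2-dimethyl-8-(triisopropylsilyloxy)chroman-6-yl]-4,4,5,5-tetramethyl-1,3,2-dioxaborolane | CC1(C)CCc2cc(B3OC(C)(C)C(C)(C)O3)cc(O[Si](C(C)C)(C(C)C)C(C)C)c2O1
F6 | step 3 | 3-[2,2-dimethyl-8-(triisopropylsilyloxy)chroman-6-yl]-5-methoxy-7-(triisopropylsilyloxy)-4H-chromen-4-one | COc1cc(O[Si](C(C)C)(C(C)C)C(C)C)cc2occ(-c3cc(O[Si](C(C)C)(C(C)C)C(C)C)c4c(c3)CCC(C)(C)O4)c(=O)c12
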